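We have no rate constants for these flasks, so we count turnovers of reagent instead: each first product has used one reagent, each double product two, and the count cannot pass what was charged.

| setting | south-east | north-east | south | ochre | blue | amber | green |
|---|---|---|---|---|---|---|---|
| starting material | 20 mM | 20 mM | 20 mM | 20 mM | 20 mM | 20 mM | 20 mM (fed, over 2.5 h) |
| reagent | 0.95 equiv | 1.3 equiv | 2.1 equiv | 0.950 equiv | 0.950 equiv (fed, over 2.5 h) | 0.950 equiv (in portions, 2, over 2.5 h) | 0.950 equiv |
| remark | run made earlier | run made earlier | run made earlier | everything together at the start | all else is in the flask from the start; the feed brings no volume worth counting | first portion at the start, last at 2.5 h | all else is in the flask from the start; the feed brings no volume worth counting |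
| time |  |  |  | 4.0 h | 4.0 h | 4.0 h | 4.0 h |

- south-east (time / h: double product / %, first product / %): 0.200: 30, 32; 0.667: 32, 32; 1.00: 31, 33; 1.50: 29, 34; 2.50: 30, 36; 3.00: 33, 31; 4.00: 33, 32
- north-east (time / h: double product / %, first product / %): 0.500: 52, 28; 1.00: 53, 27; 1.50: 53, 28; 2.50: 51, 28; 3.00: 50, 25; 4.00: 50, 28
- south (time / h: double product / %, first product / %): 0.500: 85, 4; 1.00: 89, 3; 1.50: 92, 2; 2.50: 93, 0; 3.00: 94, 0; 4.00: 91, 0

(each reading ± 2 percentage points)



1. the flask that comes out highest in amount of double product, in percent of the starting material charged; "all alike" if 1.5 percentage points covers them all (ochre / blue / amber / green / all alike)
2. amount of double product at the end, in percent of the starting material charged, ochre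
3. amount of double product at the end, in percent of the starting material charged, blue
4. amount of double product at the end, in percent of the starting material charged, amber
5. amount of double product at the end, in percent of the starting material charged, green

First, how quickly is the reagent used? In the south-east run at 0.200 h the count reads 92.0% of the starting material against 0.95 equiv charged, so nearly all of the reagent in that run reads as turned over, and the feed of 2.5 h lasts 12.5 times as long as that sample took.

Then, does slow reagent change the split? In blue and amber, as in ochre, starting material and first product stand together, and if both steps are first order in reagent, its concentration cancels from the ratio of their rates. So we expect ochre, blue and amber near the south-east reading of 31%.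

What, then, does green do? Starting material enters excess reagent, and since a turnover takes far less time than the feed, we expect each arrival to turn over twice. On this estimate reagent, the limiting reagent, lasts until about 1.19 h of the feed, and the double product of green reaches at most the double-product ceiling, the equivalents of reagent divided by two, 47.5%. Once the count has reached the charge, any first product in green lowers this by one double product for every two first products.

The forecast names green: ochre 31%, blue 31%, amber 31%, and green 43%, between 38% and 47%, below our ceiling. Its ground for green is that starting material “trickles into excess reagent and goes on to double product until the reagent runs out”.

Green comes out highest at 44.3%, with ochre at 31.3%, blue at 31.3% and amber at 31.3%. Green ends with 49% of its starting material unbound, reagent at 0% of its own charge and tris adduct, the further adduct of reagent on double product, at 0%. Green stands 3.2 percentage points under the ceiling, which is half of its 6.34% first product.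

    reagent + first product → double product (k = 90.5 M⁻¹ min⁻¹)
    reagent + double product ⇌ tris adduct (K = 200 M⁻¹, k = 409 M⁻¹ min⁻¹)
    starting material + reagent → first product (k = 72.1 M⁻¹ min⁻¹)

Take the neighbour of green with 1.60 equiv of reagent: the ceiling there is 80.0%. The computed flask holds 76.3% double product beside 7.44% first product.

(The data were computed from invented constants.)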